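## Structural features

The target is a flat, achiral chain of three heteroaromatic rings: a 6-bromo-4-methoxyindole, a 1,3-oxazole and a 5-bromopyrrole. Indole C3 is bonded to oxazole C5 and oxazole C2 to pyrrole C2, while indole C2 and oxazole C4 carry hydrogen. There is no stereocentre, so every problem is one of regiochemistry or chemoselectivity. The fragile points are the two N–H groups, the electron-rich 4-methoxyindole whose methoxy group sits peri to the oxazole, the aryl C6–Br bond that must survive all organometallic steps, and the α-bromopyrrole. The α-bromopyrrole is sensitive to acid, light and low-valent metals, so it should appear late. Oxazole C2 carries the most acidic C–H of the skeleton, but a 2-lithiooxazole opens to an isocyano enolate. The real difficulty is the oxazole C2–pyrrole C2 bond, because 2-metalated and 2-halogenated N–H pyrroles are unstable and a palladium coupling would have to tell its halide from the C6 bromide. A single bromination at pyrrole C5 is the second difficulty. The key step uses the fact that pyrrole C2 can begin as a ketone carbon on oxazole C2: a 1,4-ketoaldehyde chain on that carbon is closed with ammonia across N1–C2 and N1–C5, leaving C5 as the only open α-position for the late bromine.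

## Logic of the disconnections

**20 ⇒ 18.** The bond cut is indole N1–CH2 of the protecting group. The group is needed because a free indole N–H would consume the amide base of the metalation and would turn the 3-formyl group into a poorly electrophilic vinylogous amide. One group covers seven steps, since it tolerates hot methanolic carbonate, an amide base, dilute acid, an ammonium salt and an electrophilic bromine source. The forward step must free the nitrogen without acid and must trap the one-carbon fragment released, so that the α-bromopyrrole is spared.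

**18 ⇒ 17.** The bond cut is pyrrole C5–Br. A 1,4-dicarbonyl condensation cannot deliver a halogen at C5, and the labile α-bromopyrrole is best carried through one step only. This leaves 17, whose pyrrole has a single free α-position. The forward step must brominate once, at pyrrole C5, in preference to pyrrole C4, indole C2, C5 and C7 and oxazole C4.

**17 ⇒ 14.** The bonds cut are pyrrole N1–C2 and N1–C5. The ring is taken apart into a nitrogen source and a ketoaldehyde whose ketone carbon already sits on oxazole C2. No 2-metalated or 2-halogenated pyrrole and no palladium is needed, and the 1,4-spacing allows no regioisomer. One ring is removed and a linear four-carbon chain remains. The forward step must complete two dehydrations faster than furan formation or self-condensation of the aldehyde.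

**14 ⇒ 13.** The cut is a functional-group change: the aldehyde is masked as its dimethyl acetal. A free aldehyde cannot pass through the organomagnesium step and does not store well. The refinement of the precursor design is therefore that 13 is the isolated, storable compound and 14 is released immediately before use. The hydrolysis must be mild enough to leave the N,O-acetal of the protecting group intact.

**13 ⇒ 8 + 10.** The bond cut is oxazole C2–C(=O), the only carbon–carbon bond joining the two halves. It is chosen because C2–H is the most acidic site of 8, which makes the step convergent and leaves two simple pieces. The forward step needs a C2 carbanion that neither ring-opens nor exchanges with the C6 bromide, and an acyl donor that accepts only one addition.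

**10 ⇒ 9.** The bond cut is the amide C–N. The acyl donor comes in one step from a commercial ester that already has the correct chain length and the masked aldehyde. The aminolysis must leave the acetal untouched.

**8 ⇒ 5 + 6.** The bonds cut are oxazole C4–C5 and O1–C2. This gives the 5-substituted oxazole with C2 and C4 unsubstituted directly from an aldehyde and a one-carbon, one-nitrogen, one-carbon reagent. The aldehyde must be electrophilic enough, which is why the indole nitrogen is alkylated first.

**5 ⇒ 3.** The bond cut is indole N1–CH2. Protection is placed after formylation because the formyl group acidifies the N–H and the formylation itself is best established on the free indole. The forward step must alkylate at nitrogen only.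

**3 ⇒ 1.** The bond cut is indole C3–CHO. C3 is the most nucleophilic carbon of 1, and the one-carbon unit becomes oxazole C5. The forward step must select C3 over C2 and over the methoxy-activated C5 and C7.

## Other disconnections considered

**Alternative 1:** The cut is the indole five-membered ring at C3–C3a and N1–C2, leading to 5-bromo-2-iodo-3-methoxyaniline A2 and the silylalkyne 2-(1-SEM-pyrrol-2-yl)-5-[(trimethylsilyl)ethynyl]-1,3-oxazole A3.
- **Forward key step:** a Larock heteroannulation with zerovalent palladium formed from Pd(OAc)2. Oxidative addition into the C–I bond of A2 is followed by syn-insertion of A3, with the aryl group going to the oxazolyl-bearing carbon and palladium next to silicon. C–N reductive elimination then gives A1. Protodesilylation to A4, pyrrole bromination and SEM removal would follow.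
- **In its favour:** it is more convergent than the chosen plan, the silyl group enforces the C2/C3 regiochemistry, and the indole nitrogen needs no protection. On these three points it is the better plan.
- **Against it here:** the C–I bond of A2 lies between NH2 and OMe, the C6–Br bond is a second site for oxidative addition at the usual temperature, and the insertion must join a methoxy-flanked aryl carbon to the oxazolyl-bearing alkyne carbon. The azole nitrogens can also bind palladium. A2 and A3 both need their own syntheses, and making A3 already requires the pyrrole–oxazole bond, so the hard bond is moved and not solved.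
- **Comparison:** structurally the chosen plan keeps a purchasable indole intact where this one rebuilds it. Mechanistically the chosen plan has no palladium next to an aryl bromide. In step count this alternative is expected to be longer, since two fragment syntheses and a desilylation are added to the same two closing steps.

**Alternative 2:** The cut is N1–C7a and C3–C3a. The benzene ring arrives as 5-bromo-3-methoxybenzyne A6, released by fluoride from 4-bromo-2-methoxy-6-(trimethylsilyl)phenyl triflate A5. The N–C–C unit is 5-(2H-azirin-3-yl)-2-(1-SEM-pyrrol-2-yl)-1,3-oxazole A7.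
- **Forward key step:** the azirine nitrogen adds to A6, the resulting aryl anion adds to the C=N carbon, and ring opening with a hydrogen shift gives the indole A4.
- **In its favour:** it is metal-free, so on safety of the C–Br bond it equals the chosen plan. The innate preference of a 3-methoxyaryne for attack at the carbon remote from the methoxy group matches the required pattern. It gives the N–H indole directly, which is better than a protection and deprotection pair.
- **Against it here:** A5 needs several steps. A7 is a strained azirine without a C2 substituent that would come from a vinyl azide, which adds hazard and instability. Arynes also react with pyrroles and oxazoles as dienes and can N-arylate the indole formed. Fluoride may erode the SEM group. Making A7 again presupposes the pyrrole–oxazole bond.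
- **Comparison:** structurally this annulation is the more elegant way to make the indole ring. Mechanistically it demands chemoselectivity of a very reactive intermediate among three π-systems, where the chosen plan only asks two carbonyl groups to condense. In step count it is expected to be longer.

**Alternative 3:** The cut is oxazole C4–C5 and O1–C2, with the van Leusen cycloaddition and sulfinate elimination as the forward key step. Its product A8 is identical with 8, so as an oxazole-forming step it is the exact equal of step 3 of the chosen route.
- **What differs:** a plan centred on this step would then attach an intact pyrrole. C2 metalation and iodination would give the 2-iodooxazole A9, and Suzuki–Miyaura coupling with (1-Boc-pyrrol-2-yl)boronic acid A10 would follow.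
- **In its favour:** it is shorter by about two steps, and there it is the better plan. It uses a purchasable pyrrole building block and is well supported for the individual reaction types.
- **Against it here:** zerovalent palladium must select the oxazole C2–I bond over the indole C6–Br bond, 2-pyrrolylboronic acids protodeboronate readily, and 2-iodooxazoles are sensitive.
- **Comparison:** structurally the two plans share everything up to 8. Mechanistically the chosen plan makes the inter-ring bond by acylation and the pyrrole by condensation, with no step in which the two carbon–halogen bonds compete. The price is the longer sequence. This alternative is kept as the fallback for the key step.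

Key step: step 7

Remarks on the chemistry:
- SEM = [2-(trimethylsilyl)ethoxy]methyl; TMP = 2,2,6,6-tetramethylpiperidin-1-yl.
- Compounds 1, 6 and 9 and all reagents named are taken as purchasable.
- The transient compounds 7, 15 and 16 form as mixtures of stereoisomers whose stereocentres vanish in the same operation, so they are drawn without configuration.

## Route

Step 1
Reactants: 1 6-bromo-4-methoxy-1H-indole
Product: 3 6-bromo-4-methoxy-1H-indole-3-carbaldehyde, via C3 iminium chloride 2 (not isolated)
Conditions: POCl3, DMF, 0 °C → 40 °C; then aq NaOH, 0 °C → 90 °C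
Reagents that add atoms: N,N-dimethylformamide CN(C)C=O; water O
Why: Vilsmeier–Haack formylation; the chloroiminium ion attacks C3, the enamine-like and most nucleophilic carbon of the indole, and basic hydrolysis of iminium salt 2 releases the aldehyde; the bromide and the methyl ether are inert.

Step 2
Reactants: 3 6-bromo-4-methoxy-1H-indole-3-carbaldehyde
Product: 5 6-bromo-4-methoxy-1-SEM-1H-indole-3-carbaldehyde, via sodium indolide 4 (not isolated)
Conditions: NaH, DMF, 0 °C; then SEMCl, 0 °C → rt
Reagents that add atoms: 2-(trimethylsilyl)ethoxymethyl chloride C[Si](C)(C)CCOCCl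
Why: N-alkylation of an indolide; the formyl group acidifies the N–H so that deprotonation is clean, and the hard chloromethyl ether reacts at nitrogen; the SEM group removes the acidic proton before step 5 and restores the electrophilicity of the aldehyde for step 3.

Step 3
Reactants: 5 6-bromo-4-methoxy-1-SEM-1H-indole-3-carbaldehyde; 6 p-toluenesulfonylmethyl isocyanide (TosMIC)
Product: 8 5-(6-bromo-4-methoxy-1-SEM-1H-indol-3-yl)-1,3-oxazole, via 4-tosyl-oxazoline 7 (not isolated)
Conditions: K2CO3, MeOH, reflux
Reagents that add atoms: none
Why: van Leusen oxazole synthesis; the TosMIC anion adds to the aldehyde, the alkoxide closes on the isocyanide carbon to give oxazoline 7, and base-induced loss of p-toluenesulfinate aromatises the ring; N-alkylation prevents the aldehyde from being deactivated as an indolide, and the aryl bromide and the SEM group tolerate methanolic carbonate.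

Step 4
Reactants: 9 methyl 4,4-dimethoxybutanoate
Product: 10 N,4,4-trimethoxy-N-methylbutanamide
Conditions: MeNH(OMe)·HCl, i-PrMgCl, THF, −20 °C → 0 °C
Reagents that add atoms: N,O-dimethylhydroxylamine hydrochloride CNOC.Cl
Why: direct Weinreb aminolysis of an ester by the chloromagnesium amide formed in the flask; the chelated tetrahedral adduct prevents over-addition and the dimethyl acetal is inert to base and to the Grignard reagent.

Step 5
Reactants: 8 5-(6-bromo-4-methoxy-1-SEM-1H-indol-3-yl)-1,3-oxazole; 10 N,4,4-trimethoxy-N-methylbutanamide
Product: 13 1-[5-(6-bromo-4-methoxy-1-SEM-1H-indol-3-yl)-1,3-oxazol-2-yl]-4,4-dimethoxybutan-1-one, via 2-oxazolylmagnesium chloride 11 (not isolated), via tetrahedral magnesium adduct 12 (not isolated)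
Conditions: TMPMgCl·LiCl (1.1 equiv), THF, −20 °C; then 10, −20 °C → rt; aq NH4Cl
Reagents that add atoms: none
Why: deprotonative magnesiation of the most acidic C–H (oxazole C2) followed by Weinreb ketone synthesis; the amide base cannot undergo bromine–magnesium exchange at C6, the C2-magnesium species stays ring-closed where the lithium analogue would open, and the chelate 12 collapses to the ketone only on quench, so a single acylation is expected.

Step 6
Reactants: 13 1-[5-(6-bromo-4-methoxy-1-SEM-1H-indol-3-yl)-1,3-oxazol-2-yl]-4,4-dimethoxybutan-1-one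
Product: 14 4-[5-(6-bromo-4-methoxy-1-SEM-1H-indol-3-yl)-1,3-oxazol-2-yl]-4-oxobutanal
Conditions: 1 M aq HCl, THF, 0 °C → rt; crude product used at once
Reagents that add atoms: water O
Why: acid-catalysed hydrolysis of an aliphatic dimethyl acetal, which is far more labile than the N,O-acetal of the SEM group (its nitrogen lone pair is tied up in the indole) and than the aryl methyl ether; short contact and immediate use limit aldol self-condensation of the ketoaldehyde.

Step 7
Reactants: 14 4-[5-(6-bromo-4-methoxy-1-SEM-1H-indol-3-yl)-1,3-oxazol-2-yl]-4-oxobutanal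
Product: 17 5-(6-bromo-4-methoxy-1-SEM-1H-indol-3-yl)-2-(1H-pyrrol-2-yl)-1,3-oxazole, via open-chain carbinolamine 15 (not isolated), via pyrrolidine-2,5-diol 16 (not isolated)
Conditions: NH4OAc (10 equiv), MeOH, rt → 50 °C
Reagents that add atoms: ammonium acetate CC(=O)[O-].[NH4+]
Why: Paal–Knorr pyrrole synthesis, whose closest known form is the condensation of γ-ketoaldehydes with ammonium acetate to 2-substituted pyrroles. Ammonia from the acetate equilibrium adds to the unhindered aldehyde to give carbinolamine 15, which forms the N1–C5 bond. The nitrogen of 15 then attacks the ketone, activated by the electron-poor oxazole, in a 5-exo-trig closure that forms N1–C2 and the five-membered ring as diol 16. Two acetic-acid-assisted dehydrations of 16 give the aromatic pyrrole, which drives the sequence forward. No stereocentre remains in the product; those of 15 and 16 are transient and uncontrolled. The selectivity needed is complete cyclodehydration through nitrogen and not furan formation through the enol oxygen or oligomerisation of the aldehyde; the large excess of a nearly neutral ammonium salt and the high electrophilicity of the ketone secure it. Regiochemistry is fixed by the 1,4-spacing: the ketone carbon on oxazole C2 must become pyrrole C2 and the aldehyde carbon the unsubstituted C5. The SEM group, the aryl bromide and the oxazole are inert under these conditions.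

Step 8
Reactants: 17 5-(6-bromo-4-methoxy-1-SEM-1H-indol-3-yl)-2-(1H-pyrrol-2-yl)-1,3-oxazole
Product: 18 2-(5-bromo-1H-pyrrol-2-yl)-5-(6-bromo-4-methoxy-1-SEM-1H-indol-3-yl)-1,3-oxazole
Conditions: NBS (1.0 equiv), THF, −78 °C → −40 °C, dark
Reagents that add atoms: N-bromosuccinimide O=C1CCC(=O)N1Br
Why: electrophilic aromatic bromination; the free α-position C5 of the pyrrole is by far the most nucleophilic site, the oxazolyl group tempers the ring enough to discourage a second bromination, indole C2 is shielded by the SEM group and the 3-oxazolyl group, and the benzo ring is deactivated by its bromine.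

Step 9
Reactants: 18 2-(5-bromo-1H-pyrrol-2-yl)-5-(6-bromo-4-methoxy-1-SEM-1H-indol-3-yl)-1,3-oxazole
Product: 20 2-(5-bromo-1H-pyrrol-2-yl)-5-(6-bromo-4-methoxy-1H-indol-3-yl)-1,3-oxazole, via N-hydroxymethyl indole 19 (not isolated)
Conditions: Bu4NF, H2NCH2CH2NH2, THF, 65 °C
Reagents that add atoms: none
Why: fluoride-induced fragmentation of the SEM group; attack at silicon expels ethene and leaves hemiaminal 19, which loses formaldehyde, and ethylenediamine traps the formaldehyde as an aminal so that it cannot re-alkylate the N–H groups; the non-acidic medium is chosen to spare the α-bromopyrrole, which is stabilised by its oxazole acceptor.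

## Compound list

1 | 6-bromo-4-methoxy-1H-indole | COc1cc(Br)cc2[nH]ccc12 | starting material
2 | N-[(6-bromo-4-methoxy-1H-indol-3-yl)methylidene]-N-methylmethanaminium chloride | COc1cc(Br)cc2[nH]cc(C=[N+](C)C)c12.[Cl-] | intermediate
3 | 6-bromo-4-methoxy-1H-indole-3-carbaldehyde | COc1cc(Br)cc2[nH]cc(C=O)c12 | intermediate
4 | sodium 6-bromo-3-formyl-4-methoxyindol-1-ide | COc1cc(Br)cc2[n-]cc(C=O)c12.[Na+] | intermediate
5 | 6-bromo-4-methoxy-1-{[2-(trimethylsilyl)ethoxy]methyl}-1H-indole-3-carbaldehyde | COc1cc(Br)cc2n(COCC[Si](C)(C)C)cc(C=O)c12 | intermediate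
6 | p-toluenesulfonylmethyl isocyanide | [C-]#[N+]CS(=O)(=O)c1ccc(C)cc1 | starting material
7 | 5-(6-bromo-4-methoxy-1-{[2-(trimethylsilyl)ethoxy]methyl}-1H-indol-3-yl)-4-(4-methylbenzenesulfonyl)-4,5-dihydro-1,3-oxazole (mixture of stereoisomers) | COc1cc(Br)cc2n(COCC[Si](C)(C)C)cc(C3OC=NC3S(=O)(=O)c3ccc(C)cc3)c12 | intermediate
8 | 5-(6-bromo-4-methoxy-1-{[2-(trimethylsilyl)ethoxy]methyl}-1H-indol-3-yl)-1,3-oxazole | COc1cc(Br)cc2n(COCC[Si](C)(C)C)cc(-c3cnco3)c12 | intermediate
9 | methyl 4,4-dimethoxybutanoate | COC(=O)CCC(OC)OC | starting material
10 | N,4,4-trimethoxy-N-methylbutanamide | CON(C)C(=O)CCC(OC)OC | intermediate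
11 | [5-(6-bromo-4-methoxy-1-{[2-(trimethylsilyl)ethoxy]methyl}-1H-indol-3-yl)-1,3-oxazol-2-yl]magnesium chloride | COc1cc(Br)cc2n(COCC[Si](C)(C)C)cc(-c3cnc([Mg]Cl)o3)c12 | intermediate
12 | chloromagnesium 1-[5-(6-bromo-4-methoxy-1-{[2-(trimethylsilyl)ethoxy]methyl}-1H-indol-3-yl)-1,3-oxazol-2-yl]-4,4-dimethoxy-1-[methoxy(methyl)amino]butan-1-olate | COc1cc(Br)cc2n(COCC[Si](C)(C)C)cc(-c3cnc(C(O[Mg]Cl)(CCC(OC)OC)N(C)OC)o3)c12 | intermediate
13 | 1-[5-(6-bromo-4-methoxy-1-{[2-(trimethylsilyl)ethoxy]methyl}-1H-indol-3-yl)-1,3-oxazol-2-yl]-4,4-dimethoxybutan-1-one | COc1cc(Br)cc2n(COCC[Si](C)(C)C)cc(-c3cnc(C(=O)CCC(OC)OC)o3)c12 | intermediate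
14 | 4-[5-(6-bromo-4-methoxy-1-{[2-(trimethylsilyl)ethoxy]methyl}-1H-indol-3-yl)-1,3-oxazol-2-yl]-4-oxobutanal | COc1cc(Br)cc2n(COCC[Si](C)(C)C)cc(-c3cnc(C(=O)CCC=O)o3)c12 | intermediate
15 | 4-amino-1-[5-(6-bromo-4-methoxy-1-{[2-(trimethylsilyl)ethoxy]methyl}-1H-indol-3-yl)-1,3-oxazol-2-yl]-4-hydroxybutan-1-one | COc1cc(Br)cc2n(COCC[Si](C)(C)C)cc(-c3cnc(C(=O)CCC(N)O)o3)c12 | intermediate
16 | 2-[5-(6-bromo-4-methoxy-1-{[2-(trimethylsilyl)ethoxy]methyl}-1H-indol-3-yl)-1,3-oxazol-2-yl]pyrrolidine-2,5-diol (mixture of stereoisomers) | COc1cc(Br)cc2n(COCC[Si](C)(C)C)cc(-c3cnc(C4(O)CCC(O)N4)o3)c12 | intermediate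
17 | 5-(6-bromo-4-methoxy-1-{[2-(trimethylsilyl)ethoxy]methyl}-1H-indol-3-yl)-2-(1H-pyrrol-2-yl)-1,3-oxazole | COc1cc(Br)cc2n(COCC[Si](C)(C)C)cc(-c3cnc(-c4ccc[nH]4)o3)c12 | intermediate
18 | 2-(5-bromo-1H-pyrrol-2-yl)-5-(6-bromo-4-methoxy-1-{[2-(trimethylsilyl)ethoxy]methyl}-1H-indol-3-yl)-1,3-oxazole | COc1cc(Br)cc2n(COCC[Si](C)(C)C)cc(-c3cnc(-c4ccc(Br)[nH]4)o3)c12 | intermediate
19 | {6-bromo-3-[2-(5-bromo-1H-pyrrol-2-yl)-1,3-oxazol-5-yl]-4-methoxy-1H-indol-1-yl}methanol | COc1cc(Br)cc2n(CO)cc(-c3cnc(-c4ccc(Br)[nH]4)o3)c12 | intermediate
20 | 2-(5-bromo-1H-pyrrol-2-yl)-5-(6-bromo-4-methoxy-1H-indol-3-yl)-1,3-oxazole | COc1cc(Br)cc2[nH]cc(-c3cnc(-c4ccc(Br)[nH]4)o3)c12 | target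

## Step count and risk

Total: 9 steps. Longest linear sequence: 8 steps from 1 (steps 1, 2, 3, 5, 6, 7, 8, 9). Step 4 is a one-step side branch from 9.

**Step 7 (key step).** The most likely failure is oligomerisation of the ketoaldehyde by aldol-type or imine condensation before ring closure, or cyclodehydration through the enol oxygen (furan formation) if the medium turns too acidic. The fallback attaches a preformed pyrrole. It sets out from 8 and returns to the route at 17. Compound 8 is magnesiated at C2 with TMPMgCl·LiCl and quenched with I2 to give 5-(6-bromo-4-methoxy-1-SEM-1H-indol-3-yl)-2-iodo-1,3-oxazole F1. Suzuki–Miyaura coupling of F1 with (1-Boc-pyrrol-2-yl)boronic acid (Pd(PPh3)4, aq Na2CO3, dioxane, 70 °C; the C2–I bond should react before the C6–Br bond) should give tert-butyl 2-[5-(6-bromo-4-methoxy-1-SEM-1H-indol-3-yl)-1,3-oxazol-2-yl]-1H-pyrrole-1-carboxylate F2. NaOMe in MeOH/THF at rt then removes the carbamate to give 17.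

**Step 5.** The most likely failure is slow acyl transfer from the amide to the stabilised C2-magnesium species, which would let ring opening to the isocyano enolate or simple proton return take over. The fallback replaces acylation by carbonyl addition and oxidation. It sets out from 8 and 9 and returns at 13. Ester 9 is reduced with i-Bu2AlH (CH2Cl2, −78 °C) to 4,4-dimethoxybutanal F3. The magnesium species 11, made from 8 as in step 5, is added to the more electrophilic F3 to give racemic 1-[5-(6-bromo-4-methoxy-1-SEM-1H-indol-3-yl)-1,3-oxazol-2-yl]-4,4-dimethoxybutan-1-ol F4. Dess–Martin periodinane buffered with NaHCO3 oxidises F4 to 13.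

**Step 8.** The most likely failure is loss of site control, by a second bromination at pyrrole C4 or by competing attack on the methoxyindole. The fallback tempers the pyrrole by temporary N-acylation. It sets out from 17 and returns at 18. Boc2O with 4-(dimethylamino)pyridine in MeCN converts 17 into tert-butyl 2-[5-(6-bromo-4-methoxy-1-SEM-1H-indol-3-yl)-1,3-oxazol-2-yl]-1H-pyrrole-1-carboxylate F2. NBS in THF at −78 °C should then brominate the remaining α-position once, giving tert-butyl 2-bromo-5-[5-(6-bromo-4-methoxy-1-SEM-1H-indol-3-yl)-1,3-oxazol-2-yl]-1H-pyrrole-1-carboxylate F5. NaOMe in MeOH/THF at rt gives 18.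

**Step 9.** The most likely failure is sluggish cleavage of the indole N–SEM bond, so that prolonged heating with fluoride leads to debromination or decomposition of the α-bromopyrrole. The fallback reverses the order of the last two steps. It sets out from 17 and returns at 20. Compound 17 is deprotected with Bu4NF and ethylenediamine in THF at 65 °C, where no bromopyrrole is yet present, to give 5-(6-bromo-4-methoxy-1H-indol-3-yl)-2-(1H-pyrrol-2-yl)-1,3-oxazole F6. F6 is then brominated with NBS (1.0 equiv) in THF at −78 °C to give 20.

**Step 3.** The most likely failure is slow addition of the TosMIC anion to the electron-rich, peri-hindered aldehyde, with decomposition of the isocyanide or stalling at the oxazoline stage. The fallback joins a preformed oxazole by cross-coupling. It sets out from 1 and returns at 8. NaH and SEMCl in DMF convert 1 into 6-bromo-4-methoxy-1-SEM-1H-indole F7. N-Iodosuccinimide in DMF at 0 °C should iodinate C3 to give 6-bromo-3-iodo-4-methoxy-1-SEM-1H-indole F8. Suzuki–Miyaura coupling with 5-(4,4,5,5-tetramethyl-1,3,2-dioxaborolan-2-yl)-2-(triisopropylsilyl)-1,3-oxazole (Pd(dppf)Cl2, K3PO4, dioxane/H2O, 60 °C; C–I before C–Br) should give 5-(6-bromo-4-methoxy-1-SEM-1H-indol-3-yl)-2-(triisopropylsilyl)-1,3-oxazole F9. Bu4NF in THF at 0 °C removes the C2 silyl group to give 8.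

## Further compounds

F1 | step 7 | 5-(6-bromo-4-methoxy-1-{[2-(trimethylsilyl)ethoxy]methyl}-1H-indol-3-yl)-2-iodo-1,3-oxazole | COc1cc(Br)cc2n(COCC[Si](C)(C)C)cc(-c3cnc(I)o3)c12
F2 | step 7 | tert-butyl 2-[5-(6-bromo-4-methoxy-1-{[2-(trimethylsilyl)ethoxy]methyl}-1H-indol-3-yl)-1,3-oxazol-2-yl]-1H-pyrrole-1-carboxylate | COc1cc(Br)cc2n(COCC[Si](C)(C)C)cc(-c3cnc(-c4cccn4C(=O)OC(C)(C)C)o3)c12
F3 | step 5 | 4,4-dimethoxybutanal | COC(OC)CCC=O
F4 | step 5 | 1-[5-(6-bromo-4-methoxy-1-{[2-(trimethylsilyl)ethoxy]methyl}-1H-indol-3-yl)-1,3-oxazol-2-yl]-4,4-dimethoxybutan-1-ol (racemic) | COc1cc(Br)cc2n(COCC[Si](C)(C)C)cc(-c3cnc(C(O)CCC(OC)OC)o3)c12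
F5 | step 8 | tert-butyl 2-bromo-5-[5-(6-bromo-4-methoxy-1-{[2-(trimethylsilyl)ethoxy]methyl}-1H-indol-3-yl)-1,3-oxazol-2-yl]-1H-pyrrole-1-carboxylate | COc1cc(Br)cc2n(COCC[Si](C)(C)C)cc(-c3cnc(-c4ccc(Br)n4C(=O)OC(C)(C)C)o3)c12
F6 | step 9 | 5-(6-bromo-4-methoxy-1H-indol-3-yl)-2-(1H-pyrrol-2-yl)-1,3-oxazole | COc1cc(Br)cc2[nH]cc(-c3cnc(-c4ccc[nH]4)o3)c12
F7 | step 3 | 6-bromo-4-methoxy-1-{[2-(trimethylsilyl)ethoxy]methyl}-1H-indole | COc1cc(Br)cc2n(COCC[Si](C)(C)C)ccc12
F8 | step 3 | 6-bromo-3-iodo-4-methoxy-1-{[2-(trimethylsilyl)ethoxy]methyl}-1H-indole | COc1cc(Br)cc2n(COCC[Si](C)(C)C)cc(I)c12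
F9 | step 3 | 5-(6-bromo-4-methoxy-1-{[2-(trimethylsilyl)ethoxy]methyl}-1H-indol-3-yl)-2-(triisopropylsilyl)-1,3-oxazole | COc1cc(Br)cc2n(COCC[Si](C)(C)C)cc(-c3cnc([Si](C(C)C)(C(C)C)C(C)C)o3)c12
A1 | alternative 1 | 5-[6-bromo-4-methoxy-2-(trimethylsilyl)-1H-indol-3-yl]-2-(1-{[2-(trimethylsilyl)ethoxy]methyl}-1H-pyrrol-2-yl)-1,3-oxazole | COc1cc(Br)cc2[nH]c([Si](C)(C)C)c(-c3cnc(-c4cccn4COCC[Si](C)(C)C)o3)c12
A2 | alternative 1 | 5-bromo-2-iodo-3-methoxyaniline | COc1cc(Br)cc(N)c1I
A3 | alternative 1 | 2-(1-{[2-(trimethylsilyl)ethoxy]methyl}-1H-pyrrol-2-yl)-5-[(trimethylsilyl)ethynyl]-1,3-oxazole | C[Si](C)(C)C#Cc1cnc(-c2cccn2COCC[Si](C)(C)C)o1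
A4 | alternative 2 | 5-(6-bromo-4-methoxy-1H-indol-3-yl)-2-(1-{[2-(trimethylsilyl)ethoxy]methyl}-1H-pyrrol-2-yl)-1,3-oxazole | COc1cc(Br)cc2[nH]cc(-c3cnc(-c4cccn4COCC[Si](C)(C)C)o3)c12
A5 | alternative 2 | 4-bromo-2-methoxy-6-(trimethylsilyl)phenyl trifluoromethanesulfonate | COc1cc(Br)cc([Si](C)(C)C)c1OS(=O)(=O)C(F)(F)F
A6 | alternative 2 | 5-bromo-3-methoxybenzyne | COC1=CC(Br)=CC#C1
A7 | alternative 2 | 5-(2H-azirin-3-yl)-2-(1-{[2-(trimethylsilyl)ethoxy]methyl}-1H-pyrrol-2-yl)-1,3-oxazole | C[Si](C)(C)CCOCn1cccc1-c1ncc(C2=NC2)o1
A8 | alternative 3 | 5-(6-bromo-4-methoxy-1-{[2-(trimethylsilyl)ethoxy]methyl}-1H-indol-3-yl)-1,3-oxazole | COc1cc(Br)cc2n(COCC[Si](C)(C)C)cc(-c3cnco3)c12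
A9 | alternative 3 | 5-(6-bromo-4-methoxy-1-{[2-(trimethylsilyl)ethoxy]methyl}-1H-indol-3-yl)-2-iodo-1,3-oxazole | COc1cc(Br)cc2n(COCC[Si](C)(C)C)cc(-c3cnc(I)o3)c12
A10 | alternative 3 | [1-(tert-butoxycarbonyl)-1H-pyrrol-2-yl]boronic acid | CC(C)(C)OC(=O)n1cccc1B(O)O
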